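Assumption: the structure carries no stereodescriptor and the 18-membered cyclophane is taken as conformationally mobile, so there is no stereochemical element to control.

## Analysis of the target

The target 17 is an 18-membered macrocycle in which four benzene rings are joined in turn by two CH2CH2 bridges and two diaryl ether oxygens: ring A–CH2CH2–ring B–O–ring C–CH2CH2–ring D–O–ring A. Ring A is 1,2,4-trisubstituted, with the ring D oxygen at C1, the bridge to ring B at C2 and OH at C4, para to the ether oxygen. Ring B is a para-phenylene and ring D a meta-phenylene; ring C carries the ring B oxygen at C1, OH at C2 and the bridge to ring D at C5. There are no stereocentres. The sensitive parts are the two free phenols, which make ring A a hydroquinone monoaryl ether and ring C a catechol monoaryl ether, both easily oxidised as phenoxides, and the four benzylic methylenes. The difficulty lies in the two unsymmetrical diaryl ethers, one of them (D–O–A) flanked by a bridge, and in closing an 18-membered cyclophane through one of them. The feature the plan rests on is positional: C4 of ring A is para, and C2 of ring C is ortho, to the carbon that carries an ether oxygen. A formyl group at those two carbons activates a fluoride on the ether carbon towards a phenoxide, and can afterwards be turned into the hydroxyl by oxygen insertion.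

## Retrosynthetic reasoning

17 is taken back to the bis-formate 16. Only two ester C–O bonds are cut, so the phenols stay masked until the final, mild methanolysis.

16 is taken back to the macrocyclic dialdehyde 15 by cutting the aryl C–O bonds of both future hydroxyls (C4 of ring A, C2 of ring C) and placing a formyl carbon there. These oxygens are the only heteroatoms that are not part of the ring skeleton, so they can be introduced last and need no protecting group. The forward reaction must insert oxygen between ring and formyl carbon at both sites with aryl, not hydride, migration.

15 is opened at the bond between the ring D oxygen and C1 of ring A, which gives the seco compound 14 with a phenol on ring D and a fluoride para to the ring A formyl group. Either ether could serve as the closure. This one is chosen because the activation of ring A can be switched off and on (next paragraph), which makes the intermolecular ether formation clean. The forward reaction is an intramolecular fluoride displacement under dilution.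

14 is traced to 13 by masking only: the ring A aldehyde as a cyclic acetal and the ring D hydroxyl as a methoxymethyl ether. In 13 the ring A fluoride is dormant and the ring D oxygen is blocked, and one acid treatment releases both.

13 is cut at the bond between the ring B oxygen and C1 of ring C, giving phenol 6 and fluoroaldehyde 12. Each half holds one fluoride and one phenolic oxygen, so selectivity is the issue. In 6 the phenol is free and the fluoride dormant, and in 12 the phenol is blocked and the fluoride live. Only one pairing can therefore react.

6 is cut at the bond between ring A and its bridge carbon, giving bromide 2 and styrene 3, to be joined by hydroboration and B-alkyl cross-coupling. The acetate of 3 keeps the phenol from consuming the borane and falls off under the aqueous base of the coupling. 2 comes from 1 by acetalisation, which both silences the fluoride and shields the carbonyl from boron hydride.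

12 is cut in the same way at the bond between ring C and its bridge carbon, giving styrene 9 and bromide 10. A styrene cannot be hydroborated once an aldehyde is in the same molecule. That is why both bridges are made before the ethers and each styrene meets its bromide as a simple building block.

9 comes from 8 by methylenation of the aldehyde, and 8 from 7 by protecting the phenol.

## Alternatives that were turned down

Alternative 1: The B–O–C ether is cut between the ring B oxygen and C1 of ring C, with ring C taken back to the cyclohexanone level. CsF would remove the silyl group from the ring B oxygen of the seco α-bromoketone A1, and the phenoxide would displace bromide at the α-carbon, closing the 18-membered ring to the 2-aryloxycyclohexanone A2. Dehydrogenation of A2 to the arene and cleavage of the ring A methyl ether would follow.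
- For: an α-bromoketone is a much better electrophile than any fluoroarene, so the closure should run near room temperature, and the sp3 carbons make the chain more flexible. The two stereocentres of A2 do not matter. On the ring-closing event itself this plan is probably stronger than a fluoride displacement at about 90 °C.
- Against: ring C must be built as a saturated 4-substituted cyclohexanone and brominated in the presence of electron-rich arenes. The phenoxide is also a base and can cause loss of HBr or Favorskii contraction. Aromatising A2 means removing four hydrogens oxidatively beside four benzylic methylenes, and α-aryloxy ketones are prone to C–O cleavage under the conditions usually used. The D–O–A ether gets no help and would need a CuI-mediated coupling, and a BBr3 demethylation remains.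
- Comparison: the chosen plan keeps all four rings aromatic from commercial arenes, makes both ethers by the same activated substitution and needs only two steps after the macrocycle.

Alternative 2: The bond between ring A and its bridge carbon is cut in a rearrangement sense. The precursor is the 17-membered quinol ether A3, a cyclohexa-2,5-dienone whose C4 carries both the ring D oxygen and the bridge CH2. Acid would activate the carbonyl, the CH2 would shift from C4 to C3, and the cation left at C4 would be stabilised by the aryloxy oxygen. Proton loss would give the ring A phenol of A4, the ring C methyl ether of the target, with the ring grown to 18 members.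
- For: the crowded ether-next-to-bridge arrangement on ring A arises without substitution at a hindered arene carbon, where the chosen plan has its weakest displacement. The dienone is symmetrical, so regiochemistry is not in question, and the ring A hydroxyl emerges free. In concept it is the most economical plan.
- Against: A3 must come from oxidative dearomatisation of a para-alkylphenol with capture by the ring D phenol as a macrocyclisation, while two phenols compete for the oxidant. A primary alkyl group migrates reluctantly, and quinol aryl ethers under acid readily ionise with loss of the phenol or shift the oxygen substituent instead. Ring C still needs a methyl ether and its removal.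
- Comparison: two uncertain steps stand in a row, whereas the chosen plan has one well-known oxidation as its only real question.

Alternative 3: The C–D bridge is cut at the bond between ring C and its CH2, again as a rearrangement. The precursor is the 17-membered 1,1-diarylethene A5, in which rings C and D share one sp2 carbon. PhI(OH)OTs, a trivalent iodine reagent, in aqueous methanol would add to the methylene carbon. Ring C would then shift to that carbon with loss of iodobenzene, giving the 18-membered deoxybenzoin A6.
- For: this oxidative rearrangement is established for open-chain 1,1-diarylalkenes. Ring C, with methoxy para to the migrating carbon, should migrate clearly in preference to ring D. On migration selectivity it is at least as secure as the aryl-versus-hydride choice of the chosen key step.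
- Against: the effort goes into a CH2CH2 bridge, the easiest bond of the target, while both diaryl ethers and the closure of A5 are left to unactivated, copper-type chemistry. Ring A in A5 is a hydroquinone diether, which trivalent iodine can itself oxidise. After A6 the ketone must be reduced to CH2 and two methyl ethers cleaved.
- Comparison: three steps follow the key step here against one in the chosen plan, whose formyl carbons also do the work of making both ethers.

Key step: step 9

## Route

Step 1
Reactants: 1 3-bromo-4-fluorobenzaldehyde
Product: 2 2-(3-bromo-4-fluorophenyl)-1,3-dioxolane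
Conditions: HOCH2CH2OH (3 equiv), TsOH·H2O (cat.), toluene, reflux, Dean–Stark
Reagents that add atoms: ethylene glycol, OCCO
Why: Acid-catalysed acetalisation with azeotropic removal of water; as the dioxolane, the carbon para to fluorine is no longer an acceptor, so the ring A fluoride stays dormant and the carbonyl is shielded from boron hydride in step 2.

Step 2
Reactants: 3 4-ethenylphenyl acetate (4-acetoxystyrene); 2 2-(3-bromo-4-fluorophenyl)-1,3-dioxolane
Product: 6 4-{2-[5-(1,3-dioxolan-2-yl)-2-fluorophenyl]ethyl}phenol, via alkylborane acetate 4 (not isolated), via alkylborane phenoxide 5 (not isolated)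
Conditions: 9-BBN, THF, 0 °C→rt; 3 M aq NaOH, rt; then 2, PdCl2(dppf) (3 mol %), 65 °C; aq NH4Cl
Reagents that add atoms: none
Why: 9-BBN hydroborates the styrene at the terminal carbon while the acetate keeps the phenol from consuming B–H; aqueous NaOH then saponifies the aryl acetate and forms the hydroxyborate, which transmetalates to the arylpalladium bromide from 2 (B-alkyl Suzuki–Miyaura coupling). The dioxolane and the unactivated C–F bond are inert to these conditions.

Step 3
Reactants: 7 3-hydroxybenzaldehyde
Product: 8 3-(methoxymethoxy)benzaldehyde
Conditions: MOMCl, iPr2NEt, CH2Cl2, 0 °C→rt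
Reagents that add atoms: chloromethyl methyl ether, COCCl
Why: O-Alkylation of the phenol by the α-chloro ether under amine base; the methoxymethyl ether withstands ylide, borane, the palladium-catalysed coupling and the carbonate and fluoride of step 6, and is cleaved by the same acid that opens the dioxolane.

Step 4
Reactants: 8 3-(methoxymethoxy)benzaldehyde
Product: 9 1-ethenyl-3-(methoxymethoxy)benzene
Conditions: Ph3PCH3Br, KOtBu, THF, 0 °C→rt
Reagents that add atoms: methyltriphenylphosphonium bromide, C[P+](c1ccccc1)(c1ccccc1)c1ccccc1.[Br-]
Why: Wittig methylenation of an aryl aldehyde with the unstabilised ylide, driven by formation of the P=O bond.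

Step 5
Reactants: 9 1-ethenyl-3-(methoxymethoxy)benzene; 10 4-bromo-2-fluorobenzaldehyde
Product: 12 2-fluoro-4-{2-[3-(methoxymethoxy)phenyl]ethyl}benzaldehyde, via alkylborane 11 (not isolated)
Conditions: 9-BBN, THF, 0 °C→rt; 3 M aq K3PO4, rt; then 10, PdCl2(dppf) (5 mol %), DMF, 60 °C
Reagents that add atoms: none
Why: Terminal hydroboration followed by B-alkyl Suzuki–Miyaura coupling at the C–Br bond para to the formyl group. A slight excess of 9 leaves no B–H, and the aqueous phosphate is added before 10 so that boron is a four-coordinate borate and no longer a Lewis acid or hydride donor towards the aldehyde; the C–F bond does not undergo oxidative addition.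

Step 6
Reactants: 6 4-{2-[5-(1,3-dioxolan-2-yl)-2-fluorophenyl]ethyl}phenol; 12 2-fluoro-4-{2-[3-(methoxymethoxy)phenyl]ethyl}benzaldehyde
Product: 13 2-(4-{2-[5-(1,3-dioxolan-2-yl)-2-fluorophenyl]ethyl}phenoxy)-4-{2-[3-(methoxymethoxy)phenyl]ethyl}benzaldehyde
Conditions: K2CO3, DMSO, 90 °C
Reagents that add atoms: none
Why: Nucleophilic aromatic substitution: the phenoxide of 6 adds ortho to the formyl group of 12, which stabilises the Meisenheimer adduct, and fluoride leaves. The fluoride of 6 sits para to an acetal carbon and is not activated, and the ring D oxygen of 12 is blocked, so neither partner can condense with itself.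

Step 7
Reactants: 13 2-(4-{2-[5-(1,3-dioxolan-2-yl)-2-fluorophenyl]ethyl}phenoxy)-4-{2-[3-(methoxymethoxy)phenyl]ethyl}benzaldehyde
Product: 14 2-{4-[2-(2-fluoro-5-formylphenyl)ethyl]phenoxy}-4-[2-(3-hydroxyphenyl)ethyl]benzaldehyde
Conditions: 3 M aq HCl, THF, 50 °C
Reagents that add atoms: water, O
Why: Aqueous acid hydrolyses both acetals in one operation, the dioxolane to the ring A aldehyde and the methoxymethyl ether to the ring D phenol; without base the freed phenol does not attack the now activated fluoride.

Step 8
Reactants: 14 2-{4-[2-(2-fluoro-5-formylphenyl)ethyl]phenoxy}-4-[2-(3-hydroxyphenyl)ethyl]benzaldehyde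
Product: 15 macrocyclic dialdehyde (18-membered ring; CHO at C4 of ring A para to the ring D oxygen; CHO at C2 of ring C ortho to the ring B oxygen)
Conditions: Cs2CO3 (3 equiv), DMSO, 90 °C, slow addition of 14 (final 0.005 M)
Reagents that add atoms: none
Why: Intramolecular nucleophilic aromatic substitution: the ring D phenoxide attacks C1 of ring A para to the formyl group and fluoride leaves, closing the 18-membered ring at the aryl C–O bond; dilution suppresses chain growth. The aryloxy group on ring C is a much poorer leaving group than fluoride, so the ether made in step 6 should not exchange.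

Step 9
Reactants: 15 macrocyclic dialdehyde
Product: 16 bis-formate of the target (OCHO at C4 of ring A and at C2 of ring C)
Conditions: mCPBA (3 equiv), CH2Cl2, 0 °C→rt
Reagents that add atoms: 3-chloroperbenzoic acid, OOC(=O)c1cccc(Cl)c1
Why: This is the Baeyer–Villiger (Dakin-type) oxidation of aryloxybenzaldehydes to aryl formates, a known reaction of alkoxy- and aryloxy-substituted benzaldehydes, run here at two sites in one flask. The peracid adds to each formyl carbon to give a tetrahedral peroxy adduct (Criegee adduct), and cleavage of its O–O bond goes with a 1,2-shift of the aryl group from carbon to oxygen and loss of 3-chlorobenzoate, which forms the C4–O bond of ring A and the C2–O bond of ring C. The shift must be that of aryl and not of hydride, which would end in a carboxylic acid; on ring A the migrating carbon is para to the ring D oxygen, and on ring C it is ortho to the ring B oxygen and para to the bridge, so in both a lone-pair donor stabilises the positive charge that builds on the migrating ring. No base is added, because the acid co-product assists breakdown of the adduct in the aryl-migration sense, whereas basic peroxide conditions favour hydride loss in benzaldehydes that lack a free hydroxyl. The second requirement is that the four arene rings and the benzylic positions are not oxidised; the rings carry only aryloxy and alkyl groups, the products are formates and not free phenols, and dry CH2Cl2 keeps them from hydrolysing while peracid is present. The step closes no ring and creates no stereocentre, since the macrocycle is already in place from step 8.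

Step 10
Reactants: 16 bis-formate of the target
Product: 17 target diphenol
Conditions: K2CO3 (0.2 equiv), MeOH–THF, rt, argon; aq NH4Cl
Reagents that add atoms: none
Why: Base-catalysed transesterification; aryl formates are among the most labile esters and pass their formyl groups to methanol, while the diaryl ethers are inert. Argon protects the electron-rich phenoxides from air.

## Compound list

1 | 3-bromo-4-fluorobenzaldehyde | O=Cc1ccc(F)c(Br)c1 | starting material
2 | 2-(3-bromo-4-fluorophenyl)-1,3-dioxolane | Fc1ccc(cc1Br)C1OCCO1 | intermediate
3 | 4-ethenylphenyl acetate (4-acetoxystyrene) | CC(=O)Oc1ccc(C=C)cc1 | starting material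
4 | alkylborane acetate: 4-[2-(9-borabicyclo[3.3.1]nonan-9-yl)ethyl]phenyl acetate (not isolated) | CC(=O)Oc1ccc(CCB2C3CCCC2CCC3)cc1 | intermediate
5 | alkylborane phenoxide: 4-[2-(9-borabicyclo[3.3.1]nonan-9-yl)ethyl]phenol, present as its sodium salt and hydroxide adduct at boron (not isolated) | Oc1ccc(CCB2C3CCCC2CCC3)cc1 | intermediate
6 | 4-{2-[5-(1,3-dioxolan-2-yl)-2-fluorophenyl]ethyl}phenol | Oc1ccc(CCc2cc(ccc2F)C2OCCO2)cc1 | intermediate
7 | 3-hydroxybenzaldehyde | Oc1cccc(C=O)c1 | starting material
8 | 3-(methoxymethoxy)benzaldehyde | COCOc1cccc(C=O)c1 | intermediate
9 | 1-ethenyl-3-(methoxymethoxy)benzene | COCOc1cccc(C=C)c1 | intermediate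
10 | 4-bromo-2-fluorobenzaldehyde | O=Cc1ccc(Br)cc1F | starting material
11 | alkylborane: 9-{2-[3-(methoxymethoxy)phenyl]ethyl}-9-borabicyclo[3.3.1]nonane (not isolated) | COCOc1cccc(CCB2C3CCCC2CCC3)c1 | intermediate
12 | 2-fluoro-4-{2-[3-(methoxymethoxy)phenyl]ethyl}benzaldehyde | COCOc1cccc(CCc2ccc(C=O)c(F)c2)c1 | intermediate
13 | 2-(4-{2-[5-(1,3-dioxolan-2-yl)-2-fluorophenyl]ethyl}phenoxy)-4-{2-[3-(methoxymethoxy)phenyl]ethyl}benzaldehyde | COCOc1cccc(CCc2ccc(C=O)c(Oc3ccc(CCc4cc(ccc4F)C4OCCO4)cc3)c2)c1 | intermediate
14 | 2-{4-[2-(2-fluoro-5-formylphenyl)ethyl]phenoxy}-4-[2-(3-hydroxyphenyl)ethyl]benzaldehyde | Oc1cccc(CCc2ccc(C=O)c(Oc3ccc(CCc4cc(C=O)ccc4F)cc3)c2)c1 | intermediate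
15 | macrocyclic dialdehyde: the ring system of the target with CHO in place of each OH (C4 of ring A, C2 of ring C) | O=Cc1ccc2c(c1)CCc1ccc(cc1)Oc1cc(ccc1C=O)CCc1cccc(c1)O2 | intermediate
16 | bis-formate of the target: OCHO at C4 of ring A and at C2 of ring C | O=COc1ccc2c(c1)CCc1ccc(cc1)Oc1cc(ccc1OC=O)CCc1cccc(c1)O2 | intermediate
17 | target diphenol: 18-membered cyclophane ring A–CH2CH2–ring B–O–ring C–CH2CH2–ring D–O–ring A; ring A has the ring D oxygen at C1, the bridge at C2 and OH at C4; ring B is 1,4-phenylene; ring C has the ring B oxygen at C1, OH at C2 and the bridge at C5; ring D is 1,3-phenylene | Oc1ccc2c(c1)CCc1ccc(cc1)Oc1cc(ccc1O)CCc1cccc(c1)O2 | target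

## Step count and least certain steps

Total: 10 steps. Longest linear sequence: 8 steps (7 to 17 through steps 3 to 10); the other branch (1 to 17 through steps 1, 2 and 6 to 10) has 7.

Step 9 (key step). The most likely failure is hydride migration in the peroxy adduct competing with the aryl shift, above all at the ring A aldehyde, whose donor is an aryloxy group and weaker than an alkoxy group. A second is partial hydrolysis of the formates followed by oxidation of the freed phenol rings by excess peracid. Fallback, from 15 back to the route at 17:
- MeMgBr in THF adds to both aldehydes to give the bis(1-hydroxyethyl) macrocycle F1.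
- Dess–Martin periodinane oxidises it to the bis(methyl ketone) F2.
- mCPBA with a little CF3CO2H in CH2Cl2 then performs the Baeyer–Villiger oxidation of the aryl methyl ketones, in which no hydride is available and methyl migrates poorly, to give the bis-acetate F3.
- K2CO3 in methanol cleaves F3 to 17.

Step 8. Chain growth between molecules may outrun ring closure, because the ring A fluoride is flanked by the bridge and activated by a single formyl group. Long heating also invites slow displacement of fluoride by adventitious hydroxide. The fallback closes the ring at the other, unhindered ether; it sets out from 12 and 6 and returns at 15: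
- Aqueous HCl in THF removes the methoxymethyl group of 12 to give 2-fluoro-4-[2-(3-hydroxyphenyl)ethyl]benzaldehyde F4.
- Ethylene glycol with catalytic TsOH in toluene converts it to 3-{2-[4-(1,3-dioxolan-2-yl)-3-fluorophenyl]ethyl}phenol F5, whose fluoride is now dormant.
- Dilute aqueous HCl opens the dioxolane of 6 to 4-fluoro-3-[2-(4-hydroxyphenyl)ethyl]benzaldehyde F6.
- MOMCl and iPr2NEt protect its phenol as 4-fluoro-3-{2-[4-(methoxymethoxy)phenyl]ethyl}benzaldehyde F7.
- K2CO3 in DMSO joins F5 and F7 at the ring A fluoride, now intermolecularly and at high concentration, to give the linear ether 4-(3-{2-[4-(1,3-dioxolan-2-yl)-3-fluorophenyl]ethyl}phenoxy)-3-{2-[4-(methoxymethoxy)phenyl]ethyl}benzaldehyde F8.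
- Aqueous HCl unmasks it to 2-fluoro-4-[2-(3-{4-formyl-2-[2-(4-hydroxyphenyl)ethyl]phenoxy}phenyl)ethyl]benzaldehyde F9.
- Cs2CO3 in dilute DMSO closes the ring by attack of the ring B phenoxide ortho to the ring C formyl group, which gives 15.

Step 5. The formyl group may be reduced by the alkylborane (hydride transfer from its β-carbon) or by leftover B–H before transmetalation, and the coupling may stall by protodeboronation. The fallback avoids boron; it sets out from 9 and 10 and returns at 12:
- A Heck reaction (Pd(OAc)2, P(o-tol)3, Et3N, DMF, 100 °C), which tolerates aldehydes, gives the stilbene (E)-2-fluoro-4-{2-[3-(methoxymethoxy)phenyl]ethenyl}benzaldehyde F10.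
- Hydrogenation over Pd/C poisoned with Ph2S saturates the alkene without touching the aryl aldehyde or the C–F bond and gives 12.

Step 6. The substitution may not go to completion, since the fluoride is activated by one formyl group only. On long heating, adventitious hydroxide may displace the fluoride. The fallback changes the order of bond formation; it sets out from 6 and 10 and returns at 13:
- 6 is first joined under K2CO3 in DMSO to the more electrophilic 10, whose bromine adds inductive activation, giving 4-bromo-2-(4-{2-[5-(1,3-dioxolan-2-yl)-2-fluorophenyl]ethyl}phenoxy)benzaldehyde F11.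
- F11 is then coupled with alkylborane 11 under the conditions of step 5 to give 13. This relies on the same aldehyde-tolerant coupling as step 5.

## Further compounds

F1 | step 9 | macrocyclic bis(1-hydroxyethyl) compound, CH(OH)CH3 in place of each CHO of 15 (diastereomer mixture) | CC(O)c1ccc2c(c1)CCc1ccc(cc1)Oc1cc(ccc1C(C)O)CCc1cccc(c1)O2
F2 | step 9 | macrocyclic bis(methyl ketone), acetyl in place of each CHO of 15 | CC(=O)c1ccc2c(c1)CCc1ccc(cc1)Oc1cc(ccc1C(C)=O)CCc1cccc(c1)O2
F3 | step 9 | bis-acetate of the target | CC(=O)Oc1ccc2c(c1)CCc1ccc(cc1)Oc1cc(ccc1OC(C)=O)CCc1cccc(c1)O2
F4 | step 8 | 2-fluoro-4-[2-(3-hydroxyphenyl)ethyl]benzaldehyde | Oc1cccc(CCc2ccc(C=O)c(F)c2)c1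
F5 | step 8 | 3-{2-[4-(1,3-dioxolan-2-yl)-3-fluorophenyl]ethyl}phenol | Oc1cccc(CCc2ccc(C3OCCO3)c(F)c2)c1
F6 | step 8 | 4-fluoro-3-[2-(4-hydroxyphenyl)ethyl]benzaldehyde | Oc1ccc(CCc2cc(C=O)ccc2F)cc1
F7 | step 8 | 4-fluoro-3-{2-[4-(methoxymethoxy)phenyl]ethyl}benzaldehyde | COCOc1ccc(CCc2cc(C=O)ccc2F)cc1
F8 | step 8 | 4-(3-{2-[4-(1,3-dioxolan-2-yl)-3-fluorophenyl]ethyl}phenoxy)-3-{2-[4-(methoxymethoxy)phenyl]ethyl}benzaldehyde | COCOc1ccc(CCc2cc(C=O)ccc2Oc2cccc(CCc3ccc(C4OCCO4)c(F)c3)c2)cc1
F9 | step 8 | 2-fluoro-4-[2-(3-{4-formyl-2-[2-(4-hydroxyphenyl)ethyl]phenoxy}phenyl)ethyl]benzaldehyde | Oc1ccc(CCc2cc(C=O)ccc2Oc2cccc(CCc3ccc(C=O)c(F)c3)c2)cc1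
F10 | step 5 | (E)-2-fluoro-4-{2-[3-(methoxymethoxy)phenyl]ethenyl}benzaldehyde | COCOc1cccc(/C=C/c2ccc(C=O)c(F)c2)c1
F11 | step 6 | 4-bromo-2-(4-{2-[5-(1,3-dioxolan-2-yl)-2-fluorophenyl]ethyl}phenoxy)benzaldehyde | O=Cc1ccc(Br)cc1Oc1ccc(CCc2cc(ccc2F)C2OCCO2)cc1
A1 | alternative 1 | seco α-bromoketone: 2-bromo-4-(2-arylethyl)cyclohexanone carrying the D–O–A ether, ring A methyl ether and ring B tert-butyldimethylsilyl ether (diastereomer mixture) | COc1ccc(Oc2cccc(CCC3CCC(=O)C(Br)C3)c2)c(CCc2ccc(O[Si](C)(C)C(C)(C)C)cc2)c1
A2 | alternative 1 | macrocyclic 2-aryloxycyclohexanone, ring A methyl ether (diastereomer mixture) | COc1ccc2c(c1)CCc1ccc(cc1)OC1CC(CCC1=O)CCc1cccc(c1)O2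
A3 | alternative 2 | 17-membered 4-alkyl-4-aryloxycyclohexa-2,5-dienone (quinol ether), ring C methyl ether | O=C1C=CC2(C=C1)CCc1ccc(cc1)Oc1cc(ccc1OC)CCc1cccc(c1)O2
A4 | alternative 2 | target with ring C as methyl ether | Oc1ccc2c(c1)CCc1ccc(cc1)Oc1cc(ccc1OC)CCc1cccc(c1)O2
A5 | alternative 3 | 17-membered 1,1-diarylethene, dimethyl ether | COc1ccc2c(c1)CCc1ccc(cc1)Oc1cc(ccc1OC)C(=C)c1cccc(c1)O2
A6 | alternative 3 | 18-membered macrocyclic deoxybenzoin, dimethyl ether | COc1ccc2c(c1)CCc1ccc(cc1)Oc1cc(ccc1OC)CC(=O)c1cccc(c1)O2
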